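If I read conversion from the target peak and nothing else, the readings so far give a time at which this flask reaches the conversion asked about.

in all of them: starting material 0.029 M
- epsilon: second substrate 1 equiv; partner 1.1 equiv; free catalyst 0.13 mol%; the very flask that is asked about, followed so far
- delta: second substrate 1 equiv; partner 1.1 equiv; free catalyst 0.065 mol%; run made earlier
- flask: second substrate 1.00 equiv; partner 1.10 equiv; free catalyst 0.13 mol%

| run | time / min | target / % |
|---|---|---|
| epsilon | 1.50 | 1.4 |
| epsilon | 3.00 | 2.9 |
| epsilon | 5.00 | 4.1 |
| epsilon | 6.00 | 5.8 |
| epsilon | 8.00 | 7.8 |
| epsilon | 10.0 | 8.4 |
| epsilon | 12.0 | 8.8 |
| delta | 2.50 | 1.6 |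
| delta | 5.00 | 1.8 |
| delta | 6.00 | 3.1 |
| delta | 10.0 | 5.0 |
| delta | 12.0 | 5.1 |
| delta | 15.0 | 6.9 |

(standard deviation of a reading: 0.5 percentage points)

- what has gone from starting material into another species counts as reacted, even if it can come back
- no earlier run changes the charge of second substrate; that part of a forecast is a guess
- no earlier run changes the charge of partner; that part of a forecast is a guess

- apparent order in second substrate when 30% of the starting material are converted (percent change of the rate of making target for one percent more second substrate charged)
- apparent order in partner when 30% of the starting material are converted (percent change of the rate of making target for one percent more partner charged)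

Epsilon is this flask followed so far, and it has 8.8% target at 12.0 min. Carrying that mean pace on in a straight line puts 30% at 40.9 min, and this is my target clock: the time to a given conversion if target were the one thing made, at its mean pace so far. Delta, at half the loading, gives 65.2 min from its last reading, later than epsilon, so the clock moves with the catalyst. No run varies second substrate or partner, so I commit to the clock and to no order.

The forecast gives 0.6 for second substrate (range 0.1 to 1.05) and 0.4 for partner (range 0 to 1), and it says “both orders are largely guesses from mechanism”.

The flask gives −0.13 for second substrate and 0.64 for partner, and it reaches 30% at 10.9 min, about a quarter of my clock.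

    partner + catalyst intermediate A → free catalyst + target (k = 560 M⁻¹ min⁻¹)
    starting material + free catalyst ⇌ catalyst intermediate A (K = 130 M⁻¹, k = 710 M⁻¹ min⁻¹)
    2 free catalyst ⇌ resting dimer (K = 81000 M⁻¹, k = 960 M⁻¹ min⁻¹)
    partner + catalyst intermediate B → free catalyst + second product (k = 12000 M⁻¹ min⁻¹)
    starting material ⇌ dormant form (K = 2.10, k = 0.0250 min⁻¹)
    second substrate + free catalyst ⇌ catalyst intermediate B (K = 59.0 M⁻¹, k = 920 M⁻¹ min⁻¹)

The largest single effect on this flask's order in second substrate is the passing of starting material into the dormant form, a step that takes no catalyst . At 20.0 min the flask holds 32.3% dormant form against 13.3% target. The second case is the same run with that passage taken away, which is the premise of the clock: conversion must then go through the catalyst. With the passing of starting material into the dormant form taken away, the rate of making target at 30% conversion is 0.386 times the actual one, and the order in second substrate is −1.4.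

All runs stem from a simulated flask on assumed constants.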